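**Retrosynthetic overview**
1. The C6 vanillate ester is cut first. The 6α-alcohol then goes back to the C6 ketone, with hydride carried in by the C4 hydroxyl.
2. Feature used: the array C4(OH)–C5(H)–C6(O) beside quaternary C1, spread over the five-membered ring (C1–C5) and the seven-membered ring (C1, C5–C10). It is the retron of a semipinacol shift in which C1 moves from C6 to C5.
3. Key disconnection C1–C5: a cis-fused C6 decalinol that carries the 4β,5β-oxirane in opened, activated form (4β-OH, equatorial 5β-OMs), so that C5–O is antiperiplanar to the ring-fusion bond C6–C1.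
4. Ring order: ring A comes from (R)-carvone. Ring B is closed by Robinson annulation with but-3-en-2-one. One shift then turns six/six into five/seven.
5. The C6 oxygen is placed β by epoxidation of the linear dienone. It then steers the C4 and C5 oxygens onto the convex β face. C8 is set by methyl addition to the locked enone.

Key step: step 10

Conventions: the target locants (C1 methyl-bearing fusion carbon, C2, C3, C4 isopropyl carbinol, C5 fusion CH, C6, C7, C8 methyl carbinol, C9=C10) are kept for all bicyclic compounds. In the decalins ring A is C1–C6 and ring B is C1, C6–C10. β is the face of the C1 methyl group and α is the other face.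

Remark on the leaving group: a ring-A oxirane holds its C5–O bond near the axial direction. The bond on C6 that lies anti to it is therefore always exocyclic to ring A (C6–O in a trans-fused 6α-ol, C6–C7 in a cis-fused 6β-ol) and never C6–C1. A Lewis acid would also sooner break the tertiary C4–O bond or ionise the C8 allylic oxygen. The oxirane is therefore used as its opened equivalent of the same C4/C5 configuration, on the cis-fused 6β-decalinol.

Remark on the chiral pool: base-mediated annulation joins the butanone chain cis to the C4 side chain, so the required C1 configuration comes from (R)-carvone.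

**Step 1**
Reactants: 1 (R)-(−)-carvone
Product: 2 (5R)-dihydrocarvone
Conditions: Zn, KOH, EtOH–H2O, reflux
Reagents that add atoms: none
Why: Dissolving-metal conjugate reduction of the enone leaves the isolated isopropenyl group and the C4 stereocentre alone, and the mixture formed at the methyl-bearing carbon does not matter because that centre is enolised in step 2.

**Step 2**
Reactants: 2 (5R)-dihydrocarvone; 3 but-3-en-2-one
Product: 4 cis-fused ketol (6β-OH; 1β-methyl; 4α-isopropenyl; C8 ketone)
Conditions: KOH (cat.), EtOH, −10 to 0 °C; crystallisation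
Reagents that add atoms: none
Why: Michael addition followed by intramolecular aldol addition (the first two stages of a Robinson annulation): the more substituted enolate takes up the enone axially with isopropenyl equatorial, so the new C1–C10 bond forms cis to the C4 side chain and sets C1, the aldol closes ring B as the cis-fused ketol, and crystallisation should remove the C1 epimer before C4 is erased.

**Step 3**
Reactants: 4 cis-fused ketol
Product: 6 linear dienone (R)-7-isopropyl-4a-methyl-4,4a,5,6-tetrahydronaphthalen-2(3H)-one, via isopropenyl octalenone 5 (not isolated)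
Conditions: p-TsOH·H2O (cat.), toluene, reflux, Dean–Stark
Reagents that add atoms: none
Why: Acid-catalysed aldol dehydration gives 5, whose isopropenyl double bond then moves by protonation–deprotonation through the isopropylidene isomer and the dienol into full conjugation (C8=O, C6=C7, C4=C5), the thermodynamic sink, so that C1 remains as the only stereocentre.

**Step 4**
Reactants: 6 linear dienone
Product: 7 6β,7β-epoxy-4-en-8-one
Conditions: 30% H2O2, NaOH (cat.), MeOH, 0 °C
Reagents that add atoms: hydrogen peroxide, OO
Why: Weitz–Scheffer epoxidation: hydroperoxide adds to C6 (C4 is shielded by isopropyl) and closes onto C7, as known for linear steroidal dienones, and as in angular-methyl octalenones the β-epoxide should prevail because the axially bound β-hydroperoxy enolate closes through a chair-like cis-decalin, the minor α-epoxide being removed by chromatography.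

**Step 5**
Reactants: 7 6β,7β-epoxy-4-en-8-one
Product: 8 6β,7β-epoxy-4,9-dien-8-one
Conditions: LiN(iPr)2, THF, −78 °C; then PhS(Cl)=NtBu, −78 °C
Reagents that add atoms: none
Why: Mukaiyama dehydrogenation: C7 is blocked as an oxirane carbon, so the base can only enolise towards C9, and the sulfur adduct loses the sulfenamide by syn elimination at −78 °C without any metal that could ionise the vinyl oxirane.

**Step 6**
Reactants: 8 6β,7β-epoxy-4,9-dien-8-one
Product: 9 6β-hydroxy-4,9-dien-8-one
Conditions: SmI2, THF–MeOH, −90 °C; pH 7 buffer
Reagents that add atoms: none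
Why: Reductive opening of an α,β-epoxy ketone by two single-electron transfers: the ketyl expels the α C7–O bond, methanol protonates the enolate at C7, and the C6–O bond is never broken, so the 6β configuration is kept.

**Step 7**
Reactants: 9 6β-hydroxy-4,9-dien-8-one
Product: 11 4β,5β,6β-trihydroxy-9-en-8-one, via osmate ester 10 (not isolated)
Conditions: OsO4, TMEDA, CH2Cl2, −78 °C; then aq. Na2SO3, THF, rt
Reagents that add atoms: osmium tetroxide, O=[Os](=O)(=O)=O
Why: Hydrogen-bond-directed syn dihydroxylation: the OsO4·TMEDA complex is held by the allylic C6 hydroxyl and adds to C4=C5 from the β face, which is also the convex face of the cis-decalin, setting C4 and C5 cis to C6–OH, while the electron-poor, doubly neopentyl C9=C10 bond stays untouched.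

**Step 8**
Reactants: 11 4β,5β,6β-trihydroxy-9-en-8-one
Product: 12 9-ene-4β,5β,6β,8α-tetraol
Conditions: MeLi, CeCl3, THF, −78 °C; H2O
Reagents that add atoms: methyllithium, [Li]C
Why: 1,2-Addition of the weakly basic organocerium reagent: with isopropyl equatorial the cis-decalin is locked so that C5 stands axial on ring B and covers the α face of C8, hence methyl enters from the β face and the new oxygen ends α, while low basicity and temperature hold back retro-aldol cleavage at C6.

**Step 9**
Reactants: 12 9-ene-4β,5β,6β,8α-tetraol
Product: 13 5β-mesylate of tetraol 12 (key-step precursor)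
Conditions: MsCl, pyridine, 0 °C
Reagents that add atoms: methanesulfonyl chloride, CS(=O)(=O)Cl
Why: Sulfonylation in pyridine touches only the single secondary hydroxyl, the three tertiary ones being inert, and keeps the C5 configuration because the C–O bond is not involved.

**Step 10**
Reactants: 13 5β-mesylate
Product: 14 trans-hydroazulenone (4β,8α-dihydroxy; 5α-H; C6 ketone; C9=C10)
Conditions: Et3Al, CH2Cl2, −78 to −20 °C; aq. potassium sodium tartrate
Reagents that add atoms: none
Why: Et3Al converts the hydroxyls into aluminium alkoxides and binds the mesylate, and as the equatorial C5–O bond ionises the antiperiplanar ring-fusion bond C6–C1 slides to C5 while the C6 alkoxide becomes the ketone, a concerted semipinacol (pinacol-type) shift of a vicinal diol monosulfonate, the reaction type long used to turn ring-fusion decalinol sulfonates into hydroazulenones. The new bond C1–C5 closes the cyclopentane C1–C5 through a three-centre transition state in which C1 bridges C6 and C5 (contraction of ring A), and the same event enlarges ring B to the cycloheptenone C1, C5–C10 by taking C5 into the ring. C5 is the only new stereocentre: C1 enters from the α side, anti to the β mesylate (inversion at C5, retention at C1), which gives 5α-H and the trans ring fusion and leaves the untouched C4–O bond cis to C6. The cis-decalin sits with isopropyl equatorial, C4–OH and C6–OH axial and C5–OMs equatorial, so no hydrogen is anti to the leaving group and both neighbouring oxygens are cis to it, which shuts off elimination and oxirane formation. Two bonds are anti to C5–O, C6–C1 and C4–C3, and C1 should win because it is fully substituted and allylic and the C1–C6 bond joins two fully substituted carbons, whereas C3 is a plain CH2. Low temperature and chelation of the β-alkoxy ketone on aluminium hold back retro-aldol opening, and Et3Al is too weak a Lewis acid to ionise the C8 allylic alkoxide.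

**Step 11**
Reactants: 14 trans-hydroazulenone
Product: 15 8α-triethylsilyl ether of 14
Conditions: TESOTf, 2,6-lutidine, CH2Cl2, −78 °C
Reagents that add atoms: triethylsilyl trifluoromethanesulfonate, CC[Si](CC)(CC)OS(=O)(=O)C(F)(F)F
Why: Kinetic silylation picks the C8 hydroxyl (flanked by methyl, CH2 and vinyl) over the C4 hydroxyl (buried next to isopropyl and hydrogen-bonded to the ketone), which is needed so that C8–OH cannot carry hydride to the wrong face in step 12.

**Step 12**
Reactants: 15 8α-triethylsilyl ether
Product: 16 6α-alcohol
Conditions: Me4NBH(OAc)3, MeCN–AcOH, −30 °C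
Reagents that add atoms: none
Why: Evans–Saksena reduction: the C4 hydroxyl exchanges onto boron and hands hydride to C6 through a six-membered transition state from the side on which C4–O lies, which places the new hydroxyl α, trans to C4–OH and the C1 methyl and cis to 5-H and C8–O.

**Step 13**
Reactants: 17 vanillic acid
Product: 19 4-O-TBS-vanillic acid, via bis-silyl vanillate 18 (not isolated)
Conditions: TBSCl, imidazole, DMF, rt; then AcOH–THF–H2O, rt
Reagents that add atoms: tert-butyldimethylsilyl chloride, CC(C)(C)[Si](C)(C)Cl
Why: Exhaustive silylation followed by selective hydrolysis of the far more labile silyl ester leaves the phenol masked and the acid free.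

**Step 14**
Reactants: 16 6α-alcohol; 19 4-O-TBS-vanillic acid
Product: 20 protected vanillate
Conditions: DCC, DMAP (cat.), CH2Cl2, rt
Reagents that add atoms: none
Why: Steglich esterification acylates the only secondary hydroxyl, the tertiary C4 hydroxyl being unreactive, with retention at C6.

**Step 15**
Reactants: 20 protected vanillate
Product: 21 target CNP0243386.4
Conditions: Bu4NF, AcOH, THF, 0 °C to rt
Reagents that add atoms: none
Why: Buffered fluoride desilylation cleaves the aryl and the tertiary alkyl silyl ether in one operation under near-neutral conditions that spare the ester and the ionisable tertiary allylic alcohol.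

**Compound list**
1 | (R)-(−)-carvone | CC1=CC[C@H](CC1=O)C(C)=C | starting material
2 | (5R)-dihydrocarvone, both epimers at the methyl-bearing carbon | CC1CC[C@H](CC1=O)C(C)=C | intermediate
3 | but-3-en-2-one | CC(=O)C=C | starting material
4 | cis-fused ketol: 6β-hydroxy-1β-methyl-4α-isopropenyldecalin-8-one | O[C@]12CC(=O)CC[C@@]1(C)CC[C@@H](C(C)=C)C2 | intermediate
5 | 1β-methyl-4α-isopropenyl octalenone (C6=C7, C8 ketone) | O=C1C=C2C[C@H](C(C)=C)CC[C@]2(C)CC1 | intermediate
6 | linear dienone, (R)-7-isopropyl-4a-methyl-4,4a,5,6-tetrahydronaphthalen-2(3H)-one | O=C1C=C2C=C(C(C)C)CC[C@]2(C)CC1 | intermediate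
7 | 6β,7β-epoxy ketone (C4=C5, C8 ketone) | O=C1CC[C@@]2(C)CCC(C(C)C)=C[C@]23O[C@H]13 | intermediate
8 | 6β,7β-epoxy dienone (C4=C5, C9=C10, C8 ketone) | O=C1C=C[C@@]2(C)CCC(C(C)C)=C[C@]23O[C@H]13 | intermediate
9 | cis-fused 6β-hydroxy dienone | O=C1C=C[C@@]2(C)CCC(C(C)C)=C[C@@]2(O)C1 | intermediate
10 | 4β,5β-osmate ester, TMEDA chelate | C[N+]1(C)CC[N+](C)(C)[Os-2]12(=O)(=O)O[C@H]3[C@](O2)(C(C)C)CC[C@]4(C)C=CC(=O)C[C@]34O | intermediate
11 | 4β,5β,6β-trihydroxy enone | O=C1C=C[C@@]2(C)CC[C@@](O)(C(C)C)[C@H](O)[C@@]2(O)C1 | intermediate
12 | cis-decal-9-ene-4β,5β,6β,8α-tetraol (1β,8β-dimethyl, 4α-isopropyl) | C[C@]1(O)C=C[C@@]2(C)CC[C@@](O)(C(C)C)[C@H](O)[C@@]2(O)C1 | intermediate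
13 | 5β-mesylate of 12, key-step precursor | C[C@]1(O)C=C[C@@]2(C)CC[C@@](O)(C(C)C)[C@H](OS(C)(=O)=O)[C@@]2(O)C1 | intermediate
14 | trans-hydroazulenone, 4β,8α-diol, 5α-H, C6 ketone, key-step product | O=C1C[C@@](C)(O)C=C[C@@]2(C)CC[C@@](O)(C(C)C)[C@H]12 | intermediate
15 | 8α-triethylsilyl ether of 14, free C4 carbinol | O=C1C[C@@](C)(O[Si](CC)(CC)CC)C=C[C@@]2(C)CC[C@@](O)(C(C)C)[C@H]12 | intermediate
16 | 4β,6α-diol 8α-triethylsilyl ether | O[C@H]1C[C@@](C)(O[Si](CC)(CC)CC)C=C[C@@]2(C)CC[C@@](O)(C(C)C)[C@H]12 | intermediate
17 | vanillic acid | COc1cc(C(=O)O)ccc1O | starting material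
18 | tert-butyldimethylsilyl 4-(tert-butyldimethylsilyloxy)-3-methoxybenzoate | COc1cc(C(=O)O[Si](C)(C)C(C)(C)C)ccc1O[Si](C)(C)C(C)(C)C | intermediate
19 | 4-(tert-butyldimethylsilyloxy)-3-methoxybenzoic acid | COc1cc(C(=O)O)ccc1O[Si](C)(C)C(C)(C)C | intermediate
20 | 6α-(4-O-TBS-vanilloyl) ester, 8α-OTES | COc1cc(C(=O)O[C@H]2C[C@@](C)(O[Si](CC)(CC)CC)C=C[C@@]3(C)CC[C@@](O)(C(C)C)[C@H]23)ccc1O[Si](C)(C)C(C)(C)C | intermediate
21 | CNP0243386.4 | COc1cc(C(=O)O[C@H]2C[C@@](C)(O)C=C[C@@]3(C)CC[C@@](O)(C(C)C)[C@H]23)ccc1O | target

Total steps: 15. Longest linear sequence: 14 (steps 1–12, 14, 15).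

**Steps most likely to fail**

**Step 10.**
- What may go wrong: the C4 alkoxide may drive migration of C3 in competition with C1. The aluminium aldolate may also open by retro-aldol cleavage of C4–C5 on warming.
- Fallback (from 13, back at 14): the competing donor is masked first. Two equivalents of TMSOTf with 2,6-lutidine at −78 °C should silylate the C8 and C4 hydroxyls. The C6 hydroxyl, next to quaternary C1, should stay free, giving the 4,8-bis(trimethylsilyl) ether mesylate F1. KN(SiMe3)2 in THF at −78 °C then forms the only possible alkoxide, at C6. The base-induced pinacol-type shift gives the bis-silylated hydroazulenone F2, which cannot open by retro-aldol cleavage, and with the C4 oxygen silylated the C3 shift has no alkoxide to drive it. HF·pyridine in THF at 0 °C frees both tertiary hydroxyls and returns 14.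

**Step 7.**
- What may go wrong: osmylation may occur from the α face, or addition to the hindered trisubstituted alkene may be sluggish. The tertiary allylic β-hydroxy ketone may also lose water or open by retro-aldol cleavage while the osmate ester is cleaved.
- Fallback (from 9, back at 15): the ketone is taken out of play before the alkene is oxidised. MeLi/CeCl3 addition to 9 gives the 6β,8α-diol F3. Facial control at C8 is weaker here because ring A is not yet locked, so an epimer may have to be separated. TESOTf/2,6-lutidine silylates the less hindered C8 hydroxyl to the silyl ether F4. OsO4·TMEDA is again steered by the free C6 hydroxyl and gives, through the osmate ester F5, the 4β,5β,6β-triol F6, which carries no β-hydroxy ketone. MsCl in pyridine gives the mesylate F7, and Et3Al rearranges it directly to 15.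

**Step 4.**
- What may go wrong: facial selectivity may be poor, addition to the fully substituted C6 may be slow, or 1,6-addition may compete.
- Fallback (from 6, back at 7): the oxirane is delivered by a hydroxyl group instead of by conjugate addition. Luche reduction (NaBH4, CeCl3·7H2O, MeOH, 0 °C) should take hydride on the α face and give the 8β-dienol F8. VO(acac)2/t-BuOOH then epoxidises the allylic C6=C7 bond syn to that hydroxyl, giving the 6β,7β-epoxy alcohol F9. Dess–Martin oxidation returns 7.

**Further compounds**
F1 | step 10 | 4,8-bis(trimethylsilyl) ether of mesylate 13 | C[C@]1(O[Si](C)(C)C)C=C[C@@]2(C)CC[C@@](O[Si](C)(C)C)(C(C)C)[C@H](OS(C)(=O)=O)[C@@]2(O)C1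
F2 | step 10 | 4,8-bis(trimethylsilyl) ether of hydroazulenone 14 | O=C1C[C@@](C)(O[Si](C)(C)C)C=C[C@@]2(C)CC[C@@](O[Si](C)(C)C)(C(C)C)[C@H]12
F3 | step 7 | cis-decal-4,9-diene-6β,8α-diol | C[C@]1(O)C=C[C@@]2(C)CCC(C(C)C)=C[C@@]2(O)C1
F4 | step 7 | 8α-triethylsilyl ether of F3 | C[C@]1(O[Si](CC)(CC)CC)C=C[C@@]2(C)CCC(C(C)C)=C[C@@]2(O)C1
F5 | step 7 | 4β,5β-osmate ester of F4, TMEDA chelate | C[N+]1(C)CC[N+](C)(C)[Os-2]12(=O)(=O)O[C@H]3[C@](O2)(C(C)C)CC[C@]4(C)C=C[C@](C)(O[Si](CC)(CC)CC)C[C@]34O
F6 | step 7 | 4β,5β,6β-triol 8α-triethylsilyl ether | C[C@]1(O[Si](CC)(CC)CC)C=C[C@@]2(C)CC[C@@](O)(C(C)C)[C@H](O)[C@@]2(O)C1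
F7 | step 7 | 5β-mesylate of F6 | C[C@]1(O[Si](CC)(CC)CC)C=C[C@@]2(C)CC[C@@](O)(C(C)C)[C@H](OS(C)(=O)=O)[C@@]2(O)C1
F8 | step 4 | 8β-dienol | O[C@H]1C=C2C=C(C(C)C)CC[C@]2(C)CC1
F9 | step 4 | 6β,7β-epoxy-8β-ol | O[C@@H]1CC[C@@]2(C)CCC(C(C)C)=C[C@]23O[C@H]13
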